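**Strategy.** The route rests on disconnecting the hydroxyquinone ring (quinone atoms C1(=O), C2(OH), C3(prenyl), C4(=O), C5(chromanyl), C6(H)) into a four-carbon squarate unit and a two-carbon alkyne. A 4-alkynyl-4-hydroxycyclobutenone is assembled from 3-methoxy-4-prenylcyclobutenedione and the lithium acetylide of an (R)-3-ethynylchroman. On heating, 4π ring opening and enyne–ketene cyclisation (Moore rearrangement) should build the fully substituted quinone ring in one operation, directly at the quinone oxidation level. The step exploits the para-dicarbonyl pattern of this ring: C1–C4 map onto the cyclobutenone, C5/C6 onto the alkyne. The chroman stereocentre is set earlier by asymmetric hydrogenation of a chromene acid.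

Key step: step 14

Remark: in step 7 whichever catalyst antipode delivers the (3S)-acid is the one meant. "Prenyl" = 3-methylbut-2-en-1-yl throughout.

**Step 1**
Reactants: 1 3,5-dimethoxyphenol
Product: 2 (3,5-dimethoxyphenoxy)triisopropylsilane
Conditions: TIPSCl, imidazole, DMF, rt
Reagents that add atoms: triisopropylsilyl chloride, CC(C)[Si](Cl)(C(C)C)C(C)C
Why: Imidazole-mediated O-silylation of a phenol should give the bulky TIPS ether, which masks the oxygen as a non-directing group for the metalation that follows.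

**Step 2**
Reactants: 2 (3,5-dimethoxyphenoxy)triisopropylsilane; 3 1-bromo-3-methylbut-2-ene
Product: 5 [3,5-dimethoxy-4-(3-methylbut-2-en-1-yl)phenoxy]triisopropylsilane, via aryllithium 4 (not isolated)
Conditions: n-BuLi, THF, 0 °C to rt; then CuI (10 mol%), 3, −78 °C to rt
Reagents that add atoms: 1-bromo-3-methylbut-2-ene (3), CC(C)=CCBr
Why: Directed ortho-metalation should occur at the carbon flanked by the two methoxy groups (the hindered, weakly coordinating OTIPS group does not direct), and copper-catalysed SN2 allylation of the aryllithium should give the linear prenyl arene.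

**Step 3**
Reactants: 5 [3,5-dimethoxy-4-(3-methylbut-2-en-1-yl)phenoxy]triisopropylsilane
Product: 6 3,5-dimethoxy-4-(3-methylbut-2-en-1-yl)phenol
Conditions: TBAF, AcOH, THF, 0 °C
Reagents that add atoms: none
Why: Fluoride-mediated desilylation of an aryl silyl ether should free the phenol without touching the prenyl group.

**Step 4**
Reactants: 6 3,5-dimethoxy-4-(3-methylbut-2-en-1-yl)phenol
Product: 7 6-hydroxy-2,4-dimethoxy-3-(3-methylbut-2-en-1-yl)benzaldehyde
Conditions: MgCl2, Et3N, (CH2O)n, MeCN, reflux; then 1 M HCl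
Reagents that add atoms: paraformaldehyde (as formaldehyde), C=O
Why: Magnesium-mediated ortho-formylation (Casnati–Skattebøl) should deliver formaldehyde only to the position ortho to the phenoxide (both ortho positions are equivalent, the para position is blocked), a second equivalent of formaldehyde acting as hydride acceptor.

**Step 5**
Reactants: 7 6-hydroxy-2,4-dimethoxy-3-(3-methylbut-2-en-1-yl)benzaldehyde; 8 acrylonitrile
Product: 9 5,7-dimethoxy-6-(3-methylbut-2-en-1-yl)-2H-chromene-3-carbonitrile
Conditions: DABCO (0.5 equiv), acrylonitrile (neat), 80 °C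
Reagents that add atoms: acrylonitrile (8), C=CC#N
Why: The DABCO-mediated Baylis–Hillman/oxa-Michael annulation of salicylaldehydes with acrylonitrile should close the pyran ring and dehydrate to the 2H-chromene.

**Step 6**
Reactants: 9 5,7-dimethoxy-6-(3-methylbut-2-en-1-yl)-2H-chromene-3-carbonitrile
Product: 10 5,7-dimethoxy-6-(3-methylbut-2-en-1-yl)-2H-chromene-3-carboxylic acid
Conditions: NaOH, H2O/EtOH, reflux; then HCl
Reagents that add atoms: sodium hydroxide, [Na+].[OH-]; water, O
Why: Alkaline hydrolysis of the conjugated nitrile should give the acid, the chromene, aryl ethers and prenyl group being inert to aqueous base.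

**Step 7**
Reactants: 10 5,7-dimethoxy-6-(3-methylbut-2-en-1-yl)-2H-chromene-3-carboxylic acid
Product: 11 (3S)-5,7-dimethoxy-6-(3-methylbut-2-en-1-yl)chromane-3-carboxylic acid
Conditions: H2 (6 atm), [Ir(cod)(SIPHOX)]BArF (1 mol%; the like diastereomer, as the single enantiomer that delivers the (3S)-acid), Et3N (0.5 equiv), MeOH, 45 °C
Reagents that add atoms: none
Why: Carboxylate-directed iridium-catalysed asymmetric hydrogenation of the α,β-unsaturated acid should set C3 by catalyst-controlled hydrogen delivery to one face of C3=C4, while the prenyl alkene, which cannot bind through a carboxylate, should stay untouched.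

**Step 8**
Reactants: 11 (3S)-5,7-dimethoxy-6-(3-methylbut-2-en-1-yl)chromane-3-carboxylic acid
Product: 12 [(3R)-5,7-dimethoxy-6-(3-methylbut-2-en-1-yl)chroman-3-yl]methanol
Conditions: LiAlH4, THF, 0 °C to rt; Fieser work-up
Reagents that add atoms: none
Why: Hydride reduction of the acid to the primary alcohol should proceed through a non-enolisable carboxylate, so C3 is not at risk (the descriptor changes only through CIP priorities).

**Step 9**
Reactants: 12 [(3R)-5,7-dimethoxy-6-(3-methylbut-2-en-1-yl)chroman-3-yl]methanol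
Product: 13 (3S)-5,7-dimethoxy-6-(3-methylbut-2-en-1-yl)chromane-3-carbaldehyde
Conditions: Dess–Martin periodinane, NaHCO3, CH2Cl2, 0 °C to rt; used crude
Reagents that add atoms: none
Why: Buffered Dess–Martin oxidation should give the α-branched aldehyde under non-epimerising conditions, and the aldehyde is carried on at once.

**Step 10**
Reactants: 13 (3S)-5,7-dimethoxy-6-(3-methylbut-2-en-1-yl)chromane-3-carbaldehyde
Product: 14 (3R)-3-(2,2-dibromoethenyl)-5,7-dimethoxy-6-(3-methylbut-2-en-1-yl)chromane
Conditions: CBr4, PPh3, Zn, CH2Cl2, rt (ylide pre-formed); then 13, 0 °C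
Reagents that add atoms: carbon tetrabromide, BrC(Br)(Br)Br
Why: The first stage of the Corey–Fuchs homologation uses a non-basic ylide, so the enolisable α-stereocentre should survive.

**Step 11**
Reactants: 15 dimethyl squarate (3,4-dimethoxycyclobut-3-ene-1,2-dione); 16 allylmagnesium bromide
Product: 18 3-methoxy-4-(prop-2-en-1-yl)cyclobut-3-ene-1,2-dione, via magnesium alkoxide 17 (not isolated)
Conditions: 16, THF, −78 °C; then (CF3CO)2O, −78 °C to 0 °C
Reagents that add atoms: allylmagnesium bromide (16), C=CC[Mg]Br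
Why: 1,2-Addition of the Grignard reagent to a squarate carbonyl followed by trifluoroacetylation and loss of a methoxy group is the standard Moore–Liebeskind cyclobutenedione synthesis; allyl is used because a prenyl metal would attack through its γ-carbon.

**Step 12**
Reactants: 18 3-methoxy-4-(prop-2-en-1-yl)cyclobut-3-ene-1,2-dione; 19 2-methylbut-2-ene
Product: 20 3-methoxy-4-(3-methylbut-2-en-1-yl)cyclobut-3-ene-1,2-dione
Conditions: Grubbs II (3 mol%), 2-methylbut-2-ene/CH2Cl2, 40 °C
Reagents that add atoms: 2-methylbut-2-ene (19), CC=C(C)C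
Why: Olefin cross-metathesis with 2-methylbut-2-ene should convert the terminal allyl group into prenyl, the tetrasubstituted electron-poor ring alkene being inert.

**Step 13**
Reactants: 14 (3R)-3-(2,2-dibromoethenyl)-5,7-dimethoxy-6-(3-methylbut-2-en-1-yl)chromane; 20 3-methoxy-4-(3-methylbut-2-en-1-yl)cyclobut-3-ene-1,2-dione
Product: 22 4-hydroxy-3-methoxy-2-(3-methylbut-2-en-1-yl)-4-{[(3R)-5,7-dimethoxy-6-(3-methylbut-2-en-1-yl)chroman-3-yl]ethynyl}cyclobut-2-en-1-one, via lithium acetylide 21 (not isolated)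
Conditions: n-BuLi (2.1 equiv), THF, −78 °C; then 20, −78 °C; sat. aq NH4Cl
Reagents that add atoms: none
Why: The second stage of the Corey–Fuchs reaction (Br/Li exchange, Fritsch–Buttenberg–Wiechell shift, deprotonation) should give the acetylide, which should add 1,2 to the ketone carbonyl next to C–OMe and not to the vinylogous ester carbonyl; the new carbinol centre forms unselectively and is lost in step 14.

**Step 14**
Reactants: 22 4-hydroxy-3-methoxy-2-(3-methylbut-2-en-1-yl)-4-{[(3R)-5,7-dimethoxy-6-(3-methylbut-2-en-1-yl)chroman-3-yl]ethynyl}cyclobut-2-en-1-one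
Product: 25 2-methoxy-3-(3-methylbut-2-en-1-yl)-5-[(3R)-5,7-dimethoxy-6-(3-methylbut-2-en-1-yl)chroman-3-yl]cyclohexa-2,5-diene-1,4-dione, via enynylketene 23 (not isolated), via aryl diradical 24 (not isolated)
Conditions: toluene (0.01 M, degassed), 110 °C
Reagents that add atoms: none
Why: Heating should open the cyclobutenone by conrotatory 4π-electrocyclic cleavage of the bond between the carbinol carbon (future C1) and the carbonyl carbon (future C4), giving (Z)-enynylketene 23; the ketene carbon C4 then bonds to the distal alkyne carbon C5 to give aryl diradical 24, and transfer of the hydroxyl hydrogen to the ring σ-radical carbon C6 gives quinone 25 directly. The closest known reaction type is the Moore rearrangement of 4-alkynyl-4-hydroxycyclobutenones, which is established for alkyl-substituted alkynes. The quinone ring is the only ring closed, by a six-membered enyne–ketene cycloaromatisation (C4–C5 bond formation) that follows the electrocyclic opening of the four-membered ring. No stereocentre is created: the carbinol centre of 22 becomes sp2, and chroman C3 is a spectator whose C–H never becomes part of a conjugated or radical site. The step needs outward rotation of the hydroxyl so that the alkynyl group faces the ketene (secured by the donor OH, torquoselectivity), six- over five-membered closure (secured by the secondary alkyl group on the alkyne terminus, which does not stabilise the alternative exocyclic vinyl radical) and the correct substituent pattern (fixed in step 13 by the site of acetylide addition).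

**Step 15**
Reactants: 25 2-methoxy-3-(3-methylbut-2-en-1-yl)-5-[(3R)-5,7-dimethoxy-6-(3-methylbut-2-en-1-yl)chroman-3-yl]cyclohexa-2,5-diene-1,4-dione
Product: 26 2-hydroxy-3-(3-methylbut-2-en-1-yl)-5-[(3R)-5,7-dimethoxy-6-(3-methylbut-2-en-1-yl)chroman-3-yl]cyclohexa-2,5-diene-1,4-dione
Conditions: LiOH (2 equiv), THF/H2O, 0 °C, short time; then 1 M HCl
Reagents that add atoms: lithium hydroxide, [Li+].[OH-]
Why: Saponification of the vinylogous methyl ester by addition–elimination of hydroxide at the methoxy-bearing quinone carbon should give the hydroxyquinone, whose anion is deactivated toward further attack; low temperature and short time protect C3.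

**Compound list**

1 | 3,5-dimethoxyphenol | COc1cc(O)cc(OC)c1 | starting material
2 | (3,5-dimethoxyphenoxy)triisopropylsilane | COc1cc(O[Si](C(C)C)(C(C)C)C(C)C)cc(OC)c1 | intermediate
3 | 1-bromo-3-methylbut-2-ene (prenyl bromide) | CC(C)=CCBr | starting material
4 | [2,6-dimethoxy-4-(triisopropylsilyloxy)phenyl]lithium | COc1cc(O[Si](C(C)C)(C(C)C)C(C)C)cc(OC)c1[Li] | intermediate (not isolated)
5 | [3,5-dimethoxy-4-(3-methylbut-2-en-1-yl)phenoxy]triisopropylsilane | COc1cc(O[Si](C(C)C)(C(C)C)C(C)C)cc(OC)c1CC=C(C)C | intermediate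
6 | 3,5-dimethoxy-4-(3-methylbut-2-en-1-yl)phenol | COc1cc(O)cc(OC)c1CC=C(C)C | intermediate
7 | 6-hydroxy-2,4-dimethoxy-3-(3-methylbut-2-en-1-yl)benzaldehyde | COc1cc(O)c(C=O)c(OC)c1CC=C(C)C | intermediate
8 | acrylonitrile | C=CC#N | starting material
9 | 5,7-dimethoxy-6-(3-methylbut-2-en-1-yl)-2H-chromene-3-carbonitrile | COc1cc2c(c(OC)c1CC=C(C)C)C=C(C#N)CO2 | intermediate
10 | 5,7-dimethoxy-6-(3-methylbut-2-en-1-yl)-2H-chromene-3-carboxylic acid | COc1cc2c(c(OC)c1CC=C(C)C)C=C(C(=O)O)CO2 | intermediate
11 | (3S)-5,7-dimethoxy-6-(3-methylbut-2-en-1-yl)chromane-3-carboxylic acid | COc1cc2c(c(OC)c1CC=C(C)C)C[C@H](C(=O)O)CO2 | intermediate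
12 | [(3R)-5,7-dimethoxy-6-(3-methylbut-2-en-1-yl)chroman-3-yl]methanol | COc1cc2c(c(OC)c1CC=C(C)C)C[C@H](CO)CO2 | intermediate
13 | (3S)-5,7-dimethoxy-6-(3-methylbut-2-en-1-yl)chromane-3-carbaldehyde | COc1cc2c(c(OC)c1CC=C(C)C)C[C@H](C=O)CO2 | intermediate
14 | (3R)-3-(2,2-dibromoethenyl)-5,7-dimethoxy-6-(3-methylbut-2-en-1-yl)chromane | COc1cc2c(c(OC)c1CC=C(C)C)C[C@H](C=C(Br)Br)CO2 | intermediate
15 | dimethyl squarate (3,4-dimethoxycyclobut-3-ene-1,2-dione) | COC1=C(OC)C(=O)C1=O | starting material
16 | allylmagnesium bromide | C=CC[Mg]Br | starting material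
17 | bromomagnesium alkoxide of 4-allyl-4-hydroxy-2,3-dimethoxycyclobut-2-en-1-one | COC1=C(OC)C(CC=C)(O[Mg]Br)C1=O | intermediate (not isolated)
18 | 3-methoxy-4-(prop-2-en-1-yl)cyclobut-3-ene-1,2-dione | C=CCC1=C(OC)C(=O)C1=O | intermediate
19 | 2-methylbut-2-ene | CC=C(C)C | starting material
20 | 3-methoxy-4-(3-methylbut-2-en-1-yl)cyclobut-3-ene-1,2-dione | CC(C)=CCC1=C(OC)C(=O)C1=O | intermediate
21 | lithium acetylide of (3R)-3-ethynyl-5,7-dimethoxy-6-(3-methylbut-2-en-1-yl)chromane | COc1cc2c(c(OC)c1CC=C(C)C)C[C@H](C#C[Li])CO2 | intermediate (not isolated)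
22 | 4-hydroxy-3-methoxy-2-(3-methylbut-2-en-1-yl)-4-{[(3R)-5,7-dimethoxy-6-(3-methylbut-2-en-1-yl)chroman-3-yl]ethynyl}cyclobut-2-en-1-one (both carbinol epimers) | COc1cc2c(c(OC)c1CC=C(C)C)C[C@H](C#CC1(O)C(OC)=C(CC=C(C)C)C1=O)CO2 | intermediate
23 | (Z)-enynylketene: 4-hydroxy-3-methoxy-2-(3-methylbut-2-en-1-yl)-6-[(3R)-chroman-3-yl]hexa-1,3-dien-5-yn-1-one (chroman substituted as in 22) | COc1cc2c(c(OC)c1CC=C(C)C)C[C@H](C#C/C(O)=C(OC)\C(CC=C(C)C)=C=O)CO2 | intermediate (not isolated)
24 | aryl diradical (phenoxyl O-radical at C4–O, σ-radical at C6 of the new ring) | COc1cc2c(c(OC)c1CC=C(C)C)C[C@H](c1[c]c(O)c(OC)c(CC=C(C)C)c1[O])CO2 | intermediate (not isolated)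
25 | 2-methoxy-3-(3-methylbut-2-en-1-yl)-5-[(3R)-5,7-dimethoxy-6-(3-methylbut-2-en-1-yl)chroman-3-yl]cyclohexa-2,5-diene-1,4-dione | COc1cc2c(c(OC)c1CC=C(C)C)C[C@H](C1=CC(=O)C(OC)=C(CC=C(C)C)C1=O)CO2 | intermediate
26 | 2-hydroxy-3-(3-methylbut-2-en-1-yl)-5-[(3R)-5,7-dimethoxy-6-(3-methylbut-2-en-1-yl)chroman-3-yl]cyclohexa-2,5-diene-1,4-dione (CNP0241224.1) | COc1cc2c(c(OC)c1CC=C(C)C)C[C@H](C1=CC(=O)C(O)=C(CC=C(C)C)C1=O)CO2 | target

**Step count.** Total: 15 steps. Longest linear sequence: 13 steps (steps 1–10, then 13–15); steps 11–12 form the second branch.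

**Steps most likely to fail**

Step 14 (key step). The enynylketene may divert into five-membered ring closure to an alkylidenecyclopentenedione, or the ring σ-radical may abstract hydrogen from a chroman CH2 group instead of accepting the hydroxyl hydrogen. The fallback closes the same ring by the purely pericyclic alkenyl variant, which has no diradical; it sets out from aldehyde 13 and returns at quinone 25. Takai iodo-olefination of 13 (CHI3, CrCl2, THF, 0 °C) should give the (E)-vinyl iodide F1. Iodine–lithium exchange (t-BuLi, 2 equiv, Et2O, −78 °C) gives the vinyllithium F2, which is added to dione 20 at −78 °C to give the 4-alkenyl-4-hydroxycyclobutenone F3. Heating F3 (toluene, 110 °C) should bring about thermal ring expansion (4π opening, 6π electrocyclisation, enolisation) to the hydroquinone F4, and Ag2O (Et2O, rt) oxidises F4 to 25.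

Step 15. Base may epimerise C3 through a quinone-methide tautomer, or hydroxide may add in conjugate fashion at the unsubstituted quinone carbon. The fallback carries the oxygen as an acid-labile tert-butyl ether and avoids base at the end; it sets out from dibromoalkene 14 (with 16 and 19) and returns at target 26. Commercial di-tert-butyl squarate F5 is treated with 16 and then trifluoroacetic anhydride as in step 11 to give 3-allyl-4-tert-butoxycyclobutenedione F6. Cross-metathesis with 19 as in step 12 gives the prenyl tert-butoxy dione F7. Acetylide 21, made from 14 as in step 13, is added to F7 to give the tert-butoxy carbinol F8, which is heated as in step 14 to give the tert-butoxyquinone F9. Dilute trifluoroacetic acid (CH2Cl2, 0 °C) should then release 26 with loss of 2-methylpropene.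

Step 7. Facial selectivity may be insufficient on this hindered, electron-rich chromene acid, or the prenyl double bond may be reduced competitively. The fallback replaces catalyst control by a covalent resolution; it sets out from acid 10 and returns at alcohol 12. Hydrogenation of 10 with an achiral carboxylate-directed catalyst (Ru(OAc)2(rac-BINAP), H2, MeOH) gives the racemic acid F10. Coupling with (S)-4-benzyl-1,3-oxazolidin-2-one (EDC, DMAP, CH2Cl2) gives two diastereomeric imides, the (3S)-imide F11 and the (3R)-imide F12, which are separated by chromatography. LiBH4 (THF, H2O, 0 °C) on F11 should release 12 and the auxiliary.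

**Further compounds**

F1 | step 14 | (3R)-3-[(E)-2-iodoethenyl]-5,7-dimethoxy-6-(3-methylbut-2-en-1-yl)chromane | COc1cc2c(c(OC)c1CC=C(C)C)C[C@H](/C=C/I)CO2
F2 | step 14 | (E)-2-[(3R)-5,7-dimethoxy-6-(3-methylbut-2-en-1-yl)chroman-3-yl]ethenyllithium | COc1cc2c(c(OC)c1CC=C(C)C)C[C@H](/C=C/[Li])CO2
F3 | step 14 | 4-hydroxy-3-methoxy-2-(3-methylbut-2-en-1-yl)-4-{(E)-2-[(3R)-5,7-dimethoxy-6-(3-methylbut-2-en-1-yl)chroman-3-yl]ethenyl}cyclobut-2-en-1-one | COc1cc2c(c(OC)c1CC=C(C)C)C[C@H](/C=C/C1(O)C(OC)=C(CC=C(C)C)C1=O)CO2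
F4 | step 14 | 2-methoxy-3-(3-methylbut-2-en-1-yl)-5-[(3R)-5,7-dimethoxy-6-(3-methylbut-2-en-1-yl)chroman-3-yl]benzene-1,4-diol | COc1cc2c(c(OC)c1CC=C(C)C)C[C@H](c1cc(O)c(OC)c(CC=C(C)C)c1O)CO2
F5 | step 15 | di-tert-butyl squarate (3,4-di-tert-butoxycyclobut-3-ene-1,2-dione) | CC(C)(C)OC1=C(OC(C)(C)C)C(=O)C1=O
F6 | step 15 | 3-tert-butoxy-4-(prop-2-en-1-yl)cyclobut-3-ene-1,2-dione | C=CCC1=C(OC(C)(C)C)C(=O)C1=O
F7 | step 15 | 3-tert-butoxy-4-(3-methylbut-2-en-1-yl)cyclobut-3-ene-1,2-dione | CC(C)=CCC1=C(OC(C)(C)C)C(=O)C1=O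
F8 | step 15 | 3-tert-butoxy-4-hydroxy-2-(3-methylbut-2-en-1-yl)-4-{[(3R)-5,7-dimethoxy-6-(3-methylbut-2-en-1-yl)chroman-3-yl]ethynyl}cyclobut-2-en-1-one | COc1cc2c(c(OC)c1CC=C(C)C)C[C@H](C#CC1(O)C(OC(C)(C)C)=C(CC=C(C)C)C1=O)CO2
F9 | step 15 | 2-tert-butoxy-3-(3-methylbut-2-en-1-yl)-5-[(3R)-5,7-dimethoxy-6-(3-methylbut-2-en-1-yl)chroman-3-yl]cyclohexa-2,5-diene-1,4-dione | COc1cc2c(c(OC)c1CC=C(C)C)C[C@H](C1=CC(=O)C(OC(C)(C)C)=C(CC=C(C)C)C1=O)CO2
F10 | step 7 | racemic 5,7-dimethoxy-6-(3-methylbut-2-en-1-yl)chromane-3-carboxylic acid | COc1cc2c(c(OC)c1CC=C(C)C)CC(C(=O)O)CO2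
F11 | step 7 | (4S)-4-benzyl-3-{[(3S)-5,7-dimethoxy-6-(3-methylbut-2-en-1-yl)chroman-3-yl]carbonyl}-1,3-oxazolidin-2-one | COc1cc2c(c(OC)c1CC=C(C)C)C[C@H](C(=O)N1[C@@H](Cc3ccccc3)COC1=O)CO2
F12 | step 7 | (4S)-4-benzyl-3-{[(3R)-5,7-dimethoxy-6-(3-methylbut-2-en-1-yl)chroman-3-yl]carbonyl}-1,3-oxazolidin-2-one | COc1cc2c(c(OC)c1CC=C(C)C)C[C@@H](C(=O)N1[C@@H](Cc3ccccc3)COC1=O)CO2
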